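## Retrosynthetic overview

- The heptane chain is numbered C1–C7 from the arylethyl end; the oxane ring is O/C3/C4/C5/C6/C7 with the carbinol at C5. The plan rests on C3: it lies two carbons from the electron-rich guaiacyl ring on C1, so with C1–C3 unsaturation it is one terminus of an aryl-stabilised allyl cation and the O–C3 ring bond can be formed reversibly.
- The O–C3 bond (the only ring, closed last) is disconnected to the acyclic C1 carbinol / C2=C3 alkene 18, with C7–OH free, C5–OTBS, and the C7 aryl deactivated as its pivalate.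
- C2=C3 comes from cross-metathesis of the C3–C7 alkene 13 with the racemic aryl vinyl carbinol 17.
- C6–C7 and C4–C5 come from two reagent-controlled allylations starting at O-pivaloylvanillin (C7 first, then C5 syn), with TES/TBS differentiation of the two carbinols.
- After ring closure: hydrogenation (styrene and benzyl ether), desilylation, methanolysis of the pivalate.

Key step: step 11

Assumption (sense of induction): (R)-TRIP is taken to direct allylboration with allylBpin to the Re face of aryl aldehydes, so the (S)-acid is specified in step 2; the B-allyldiisopinocampheylborane derived from (+)-α-pinene is taken to add to the Si face of aldehydes (step 5).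

## Route

Step 1
Reactants: 1 vanillin
Product: 2 4-formyl-2-methoxyphenyl pivalate (O-pivaloylvanillin)
Conditions: PivCl (1.1 equiv), Et3N (1.5 equiv), DMAP (cat.), CH2Cl2, 0 °C → rt
Reagents that add atoms: pivaloyl chloride, CC(C)(C)C(Cl)=O
Why: DMAP-catalysed O-acylation of the phenol; the hindered, electron-withdrawing ester is chosen so that the future C7 benzylic C–O bond cannot ionise later.

Step 2
Reactants: 2 O-pivaloylvanillin; 3 allylboronic acid pinacol ester
Product: 5 4-[(1S)-1-hydroxybut-3-en-1-yl]-2-methoxyphenyl pivalate (carbinol = C7), via pinacol borate ester 4 (not isolated)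
Conditions: (S)-TRIP (5 mol%), toluene, −30 °C; aq. NaHCO3 work-up
Reagents that add atoms: none
Why: Chiral phosphoric acid-catalysed allylboration of an aryl aldehyde through a chair six-membered transition state in which the acid binds the boronate oxygen and the formyl hydrogen; the (S)-acid should deliver allyl to the Si face and set C7 as (S).

Step 3
Reactants: 5 homoallylic alcohol
Product: 6 4-[(1S)-1-(triethylsilyloxy)but-3-en-1-yl]-2-methoxyphenyl pivalate
Conditions: TESCl (1.2 equiv), imidazole (2 equiv), CH2Cl2, 0 °C → rt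
Reagents that add atoms: chlorotriethylsilane, CC[Si](Cl)(CC)CC
Why: Standard silylation; the TES ether masks C7–OH through the second allylation and can later be removed in the presence of a secondary TBS ether.

Step 4
Reactants: 6 TES ether
Product: 8 2-methoxy-4-[(1S)-3-oxo-1-(triethylsilyloxy)propyl]phenyl pivalate, via secondary ozonide 7 (not isolated)
Conditions: O3, CH2Cl2, −78 °C (Sudan III end point); PPh3, −78 °C → rt; used crude
Reagents that add atoms: ozone, [O-][O+]=O
Why: Ozonolysis with reductive work-up cleaves the terminal alkene far faster than the acyloxy-deactivated arene is attacked; the indicator prevents over-ozonation and the β-silyloxy aldehyde is carried on without chromatography to avoid β-elimination.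

Step 5
Reactants: 8 β-silyloxy aldehyde; 9 B-allyldiisopinocampheylborane derived from (+)-α-pinene (dIpc2B-allyl)
Product: 11 4-[(1S,3S)-3-hydroxy-1-(triethylsilyloxy)hex-5-en-1-yl]-2-methoxyphenyl pivalate (new carbinol = C5), via diisopinocampheyl borinate 10 (not isolated)
Conditions: Et2O, −78 °C; then pH 7 phosphate buffer, MeOH, 30% H2O2, 0 °C → rt
Reagents that add atoms: none
Why: Brown allylboration through a chair Zimmerman–Traxler transition state; the isopinocampheyl ligands should override the weak 1,3-bias of the β-silyloxy aldehyde and direct Si-face addition, giving (S)-C5, 1,3-syn to C7, while the buffered oxidative work-up spares the aryl pivalate; any anti diastereomer should be removable by chromatography.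

Step 6
Reactants: 11 mono-TES syn-diol
Product: 12 4-[(1S,3S)-3-(tert-butyldimethylsilyloxy)-1-(triethylsilyloxy)hex-5-en-1-yl]-2-methoxyphenyl pivalate
Conditions: TBSOTf (1.3 equiv), 2,6-lutidine (2 equiv), CH2Cl2, −78 → 0 °C
Reagents that add atoms: tert-butyldimethylsilyl triflate, CC(C)(C)[Si](C)(C)OS(=O)(=O)C(F)(F)F
Why: Silyl triflate with a hindered base silylates the secondary C5–OH quickly without touching the TES ether or the ester.

Step 7
Reactants: 12 bis-silyl ether
Product: 13 4-[(1S,3S)-3-(tert-butyldimethylsilyloxy)-1-hydroxyhex-5-en-1-yl]-2-methoxyphenyl pivalate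
Conditions: PPTS (0.2 equiv), MeOH/CH2Cl2 (1:1), 0 °C
Reagents that add atoms: none
Why: Mild acid methanolysis cleaves a TES ether much faster than a TBS ether, and the pivalate-deactivated C7 position should not ionise under these conditions, so C7–OH is freed with C5 still protected.

Step 8
Reactants: 1 vanillin
Product: 14 4-(benzyloxy)-3-methoxybenzaldehyde (O-benzylvanillin)
Conditions: BnBr (1.1 equiv), K2CO3 (1.5 equiv), DMF, rt
Reagents that add atoms: benzyl bromide, BrCc1ccccc1
Why: Williamson etherification of the phenol; the benzyl ether keeps this ring electron-rich for the key step and is removed in the hydrogenation.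

Step 9
Reactants: 14 O-benzylvanillin; 15 vinylmagnesium bromide
Product: 17 rac-1-[4-(benzyloxy)-3-methoxyphenyl]prop-2-en-1-ol, via bromomagnesium alkoxide 16 (not isolated)
Conditions: THF, 0 °C; sat. aq. NH4Cl
Reagents that add atoms: none
Why: Grignard 1,2-addition to the aldehyde; the carbinol is left racemic on purpose because this centre is ionised in step 11, and the acid-sensitive product is used without acidic handling.

Step 10
Reactants: 13 C3–C7 alkene; 17 racemic aryl vinyl carbinol (3 equiv)
Product: 18 (2E,5S,7S)-1-[4-(benzyloxy)-3-methoxyphenyl]-5-(tert-butyldimethylsilyloxy)-7-[3-methoxy-4-(pivaloyloxy)phenyl]hept-2-ene-1,7-diol (both C1 epimers)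
Conditions: Hoveyda–Grubbs II (5 mol%), 1,4-benzoquinone (10 mol%), CH2Cl2, 40 °C, Ar sparge; filtration through Et3N-deactivated silica
Reagents that add atoms: none
Why: Olefin cross-metathesis of a type I terminal alkene with an excess of a secondary allylic alcohol should give the (E)-disubstituted alkene; benzoquinone suppresses ruthenium hydride isomerisation of the allylic alcohol.

Step 11
Reactants: 18 hydroxy allylic alcohol (epimers at C1)
Product: 21 4-[(2S,4S,6R)-6-{(E)-2-[4-(benzyloxy)-3-methoxyphenyl]ethenyl}-4-(tert-butyldimethylsilyloxy)oxan-2-yl]-2-methoxyphenyl pivalate (2,6-cis), via allyl cation perrhenate 19 (not isolated), via 2,6-trans oxane 20 (not isolated)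
Conditions: Re2O7 (5 mol%), CH2Cl2 (0.02 M), 0 °C → rt; Et3N quench
Reagents that add atoms: none
Why: Re2O7 converts the doubly activated C1 carbinol of either epimer into an allylic perrhenate that ionises to the (E)-1-aryl allyl cation 19, stabilised by the para-benzyloxy group, and the C7 hydroxyl captures its C3 terminus to form the O–C3 bond; this is the known rhenium(VII)-catalysed allylic alcohol transposition/etherification that gives 2,6-cis-tetrahydropyrans under thermodynamic control. The oxane closes in a 6-exo mode with respect to the allyl system, the C1=C2 bond remaining outside the ring as the conjugated (E)-styrene, whereas capture at C1 would require an eight-membered ring. The new C3 stereocentre is set by equilibration, not by kinetic facial bias: the C3–O bond of 20 and 21 is the allylic ether of an electron-rich styrene and should re-ionise under the reaction conditions. The mixture should therefore drain to the chair of 21 with aryl and styryl groups both equatorial and only the C5 silyloxy group axial, since 20 must place either the styryl group axial and syn to that silyloxy group or the aryl group axial. The step needs chemoselective ionisation at C1/C3 only; the pivalate secures this by making the C7 aryl too electron-poor for benzylic C7–O heterolysis, so C7 and the non-ionisable C5 remain fixed stereochemical references. High dilution and the basic quench are meant to limit intermolecular etherification and acid-promoted desilylation.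

Step 12
Reactants: 21 cis-styryl oxane
Product: 22 4-[(2S,4S,6S)-4-(tert-butyldimethylsilyloxy)-6-[2-(4-hydroxy-3-methoxyphenyl)ethyl]oxan-2-yl]-2-methoxyphenyl pivalate
Conditions: H2 (1 atm), 10% Pd/C, EtOAc, rt
Reagents that add atoms: none
Why: Heterogeneous hydrogenation saturates the styrene and hydrogenolyses the aryl benzyl ether in one operation; the neutral, aprotic solvent and the acyloxy-deactivated C7 aryl should keep the ring C–O bonds intact.

Step 13
Reactants: 22 silyl ether
Product: 23 4-[(2S,4S,6S)-4-hydroxy-6-[2-(4-hydroxy-3-methoxyphenyl)ethyl]oxan-2-yl]-2-methoxyphenyl pivalate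
Conditions: HF·pyridine, pyridine, THF, 0 °C → rt
Reagents that add atoms: none
Why: Buffered fluoride cleaves the secondary TBS ether; doing this while the pivalate is still in place keeps the C7 benzylic ether inert to the mildly acidic medium.

Step 14
Reactants: 23 aryl pivalate
Product: 24 (2S,4S,6S)-2-(4-hydroxy-3-methoxyphenyl)-6-[2-(4-hydroxy-3-methoxyphenyl)ethyl]oxan-4-ol (target, CNP0120286.2)
Conditions: K2CO3 (0.3 equiv), MeOH, rt
Reagents that add atoms: none
Why: Base-catalysed transesterification of the aryl ester with methanol frees the last phenol under conditions mild enough to leave the cis-oxane and its three stereocentres untouched.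

## Compound list

1 | vanillin | COc1cc(C=O)ccc1O | starting material
2 | 4-formyl-2-methoxyphenyl pivalate | COc1cc(C=O)ccc1OC(=O)C(C)(C)C | intermediate
3 | allylboronic acid pinacol ester | C=CCB1OC(C)(C)C(C)(C)O1 | starting material
4 | pinacol borate ester of 5 | C=CC[C@H](OB1OC(C)(C)C(C)(C)O1)c1ccc(OC(=O)C(C)(C)C)c(OC)c1 | intermediate
5 | 4-[(1S)-1-hydroxybut-3-en-1-yl]-2-methoxyphenyl pivalate | C=CC[C@H](O)c1ccc(OC(=O)C(C)(C)C)c(OC)c1 | intermediate
6 | 4-[(1S)-1-(triethylsilyloxy)but-3-en-1-yl]-2-methoxyphenyl pivalate | C=CC[C@H](O[Si](CC)(CC)CC)c1ccc(OC(=O)C(C)(C)C)c(OC)c1 | intermediate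
7 | secondary ozonide (1,2,4-trioxolane) of 6 | CC[Si](CC)(CC)O[C@@H](CC1OCOO1)c1ccc(OC(=O)C(C)(C)C)c(OC)c1 | intermediate
8 | 2-methoxy-4-[(1S)-3-oxo-1-(triethylsilyloxy)propyl]phenyl pivalate | O=CC[C@H](O[Si](CC)(CC)CC)c1ccc(OC(=O)C(C)(C)C)c(OC)c1 | intermediate
9 | B-allyldiisopinocampheylborane from (+)-α-pinene (dIpc2B-allyl) | C=CCB([C@@H]1C[C@@H]2C[C@H]([C@H]1C)C2(C)C)[C@@H]1C[C@@H]2C[C@H]([C@H]1C)C2(C)C | starting material
10 | diisopinocampheyl borinate of 11 | C=CC[C@H](OB([C@@H]1C[C@@H]2C[C@H]([C@H]1C)C2(C)C)[C@@H]1C[C@@H]2C[C@H]([C@H]1C)C2(C)C)C[C@H](O[Si](CC)(CC)CC)c1ccc(OC(=O)C(C)(C)C)c(OC)c1 | intermediate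
11 | 4-[(1S,3S)-3-hydroxy-1-(triethylsilyloxy)hex-5-en-1-yl]-2-methoxyphenyl pivalate | C=CC[C@H](O)C[C@H](O[Si](CC)(CC)CC)c1ccc(OC(=O)C(C)(C)C)c(OC)c1 | intermediate
12 | 4-[(1S,3S)-3-(tert-butyldimethylsilyloxy)-1-(triethylsilyloxy)hex-5-en-1-yl]-2-methoxyphenyl pivalate | C=CC[C@H](O[Si](C)(C)C(C)(C)C)C[C@H](O[Si](CC)(CC)CC)c1ccc(OC(=O)C(C)(C)C)c(OC)c1 | intermediate
13 | 4-[(1S,3S)-3-(tert-butyldimethylsilyloxy)-1-hydroxyhex-5-en-1-yl]-2-methoxyphenyl pivalate | C=CC[C@H](O[Si](C)(C)C(C)(C)C)C[C@H](O)c1ccc(OC(=O)C(C)(C)C)c(OC)c1 | intermediate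
14 | 4-(benzyloxy)-3-methoxybenzaldehyde | COc1cc(C=O)ccc1OCc1ccccc1 | intermediate
15 | vinylmagnesium bromide | C=C[Mg]Br | starting material
16 | bromomagnesium alkoxide of 17 | C=CC(O[Mg]Br)c1ccc(OCc2ccccc2)c(OC)c1 | intermediate
17 | rac-1-[4-(benzyloxy)-3-methoxyphenyl]prop-2-en-1-ol | C=CC(O)c1ccc(OCc2ccccc2)c(OC)c1 | intermediate
18 | (2E,5S,7S)-1-[4-(benzyloxy)-3-methoxyphenyl]-5-(tert-butyldimethylsilyloxy)-7-[3-methoxy-4-(pivaloyloxy)phenyl]hept-2-ene-1,7-diol, both C1 epimers | OC(/C=C/C[C@H](O[Si](C)(C)C(C)(C)C)C[C@H](O)c1ccc(OC(=O)C(C)(C)C)c(OC)c1)c1ccc(OCc2ccccc2)c(OC)c1 | intermediate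
19 | (E)-1-aryl allyl cation of 18 as its perrhenate ion pair | COc1cc([CH+]/C=C/C[C@H](O[Si](C)(C)C(C)(C)C)C[C@H](O)c2ccc(OC(=O)C(C)(C)C)c(OC)c2)ccc1OCc1ccccc1.[O-][Re](=O)(=O)=O | intermediate
20 | 2,6-trans oxane, (2S,4S,6S) C3-epimer of 21 | COc1cc(/C=C/[C@@H]2C[C@H](O[Si](C)(C)C(C)(C)C)C[C@@H](c3ccc(OC(=O)C(C)(C)C)c(OC)c3)O2)ccc1OCc1ccccc1 | intermediate
21 | 4-[(2S,4S,6R)-6-{(E)-2-[4-(benzyloxy)-3-methoxyphenyl]ethenyl}-4-(tert-butyldimethylsilyloxy)oxan-2-yl]-2-methoxyphenyl pivalate | COc1cc(/C=C/[C@H]2C[C@H](O[Si](C)(C)C(C)(C)C)C[C@@H](c3ccc(OC(=O)C(C)(C)C)c(OC)c3)O2)ccc1OCc1ccccc1 | intermediate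
22 | 4-[(2S,4S,6S)-4-(tert-butyldimethylsilyloxy)-6-[2-(4-hydroxy-3-methoxyphenyl)ethyl]oxan-2-yl]-2-methoxyphenyl pivalate | COc1cc(CC[C@H]2C[C@H](O[Si](C)(C)C(C)(C)C)C[C@@H](c3ccc(OC(=O)C(C)(C)C)c(OC)c3)O2)ccc1O | intermediate
23 | 4-[(2S,4S,6S)-4-hydroxy-6-[2-(4-hydroxy-3-methoxyphenyl)ethyl]oxan-2-yl]-2-methoxyphenyl pivalate | COc1cc(CC[C@H]2C[C@H](O)C[C@@H](c3ccc(OC(=O)C(C)(C)C)c(OC)c3)O2)ccc1O | intermediate
24 | (2S,4S,6S)-2-(4-hydroxy-3-methoxyphenyl)-6-[2-(4-hydroxy-3-methoxyphenyl)ethyl]oxan-4-ol | COc1cc(CC[C@H]2C[C@H](O)C[C@@H](c3ccc(O)c(OC)c3)O2)ccc1O | target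

## Step count and risks

Total step count: 14. Longest linear sequence: 12 (steps 1–7 and 10–14).

Steps most likely to fail:

1. Step 11. Under the acidic rhenium conditions the C5 silyl ether may be lost, the allyl cation may lose a proton from C4 to give a 1-aryl diene, or the C3 epimers may not fully equilibrate. Fallback: the same O–C3 bond is made by conjugate addition instead of cation capture. It sets out from 18, whose doubly activated C1 carbinol is oxidised with MnO2 (CH2Cl2) to the (E)-enone F2. DBU (cat., CH2Cl2, rt) then promotes intramolecular oxa-Michael addition of the C7 hydroxyl under thermodynamic control to the 2,6-cis oxane ketone F3. NaBH4 (THF/EtOH, 0 °C) gives the C1 carbinol F4 as both epimers. Hydrogenolysis (H2, Pd/C, EtOAc with a little AcOH) removes the para-alkoxybenzylic hydroxyl and the benzyl ether together, and the route is rejoined at 22.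

2. Step 10. Ruthenium hydrides may isomerise the secondary 1-aryl allylic alcohol to the propiophenone, and the electron-rich carbinol may undergo 1,3-transposition or premature ionisation, so that cross-metathesis stalls. Fallback: it sets out from 17, which is oxidised with MnO2 to the aryl vinyl ketone F1, a well-behaved electron-poor metathesis partner. Cross-metathesis of F1 with 13 (Hoveyda–Grubbs II, CH2Cl2, 40 °C) gives the (E)-enone F2. Luche reduction (NaBH4, CeCl3·7H2O, MeOH, −40 °C) returns the C1 carbinol as both epimers, rejoining the route at 18.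

3. Step 12. Hydrogenolysis of the allylic C3–O ring bond (and, more slowly, of the benzylic C7–O bond) may compete with saturation of the styrene. Fallback: it sets out from 21, whose alkene is reduced without a metal by diimide (2-nitrobenzenesulfonyl hydrazide, Et3N, CH2Cl2, rt) to the saturated benzyl ether F5. With no allylic C–O bond left, the benzyl ether is then cleaved by transfer hydrogenolysis (1,4-cyclohexadiene, Pd/C, EtOH), rejoining the route at 22.

## Further compounds

F1 | step 10 | 1-[4-(benzyloxy)-3-methoxyphenyl]prop-2-en-1-one | C=CC(=O)c1ccc(OCc2ccccc2)c(OC)c1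
F2 | step 10 | 4-[(1S,3S,5E)-7-[4-(benzyloxy)-3-methoxyphenyl]-3-(tert-butyldimethylsilyloxy)-1-hydroxy-7-oxohept-5-en-1-yl]-2-methoxyphenyl pivalate | O=C(/C=C/C[C@H](O[Si](C)(C)C(C)(C)C)C[C@H](O)c1ccc(OC(=O)C(C)(C)C)c(OC)c1)c1ccc(OCc2ccccc2)c(OC)c1
F3 | step 11 | 4-[(2S,4S,6R)-6-{2-[4-(benzyloxy)-3-methoxyphenyl]-2-oxoethyl}-4-(tert-butyldimethylsilyloxy)oxan-2-yl]-2-methoxyphenyl pivalate | O=C(C[C@H]1C[C@H](O[Si](C)(C)C(C)(C)C)C[C@@H](c2ccc(OC(=O)C(C)(C)C)c(OC)c2)O1)c1ccc(OCc2ccccc2)c(OC)c1
F4 | step 11 | 4-[(2S,4S,6S)-6-{2-[4-(benzyloxy)-3-methoxyphenyl]-2-hydroxyethyl}-4-(tert-butyldimethylsilyloxy)oxan-2-yl]-2-methoxyphenyl pivalate, both carbinol epimers | OC(C[C@H]1C[C@H](O[Si](C)(C)C(C)(C)C)C[C@@H](c2ccc(OC(=O)C(C)(C)C)c(OC)c2)O1)c1ccc(OCc2ccccc2)c(OC)c1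
F5 | step 12 | 4-[(2S,4S,6S)-6-{2-[4-(benzyloxy)-3-methoxyphenyl]ethyl}-4-(tert-butyldimethylsilyloxy)oxan-2-yl]-2-methoxyphenyl pivalate | COc1cc(CC[C@H]2C[C@H](O[Si](C)(C)C(C)(C)C)C[C@@H](c3ccc(OC(=O)C(C)(C)C)c(OC)c3)O2)ccc1OCc1ccccc1
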